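**Assumption:** recrystallised (3R,3′R,6′R)-lutein from marigold, a bulk nutraceutical, is accepted as a cheap commercial starting material.

## Retrosynthetic overview

1. Target ⇒ lutein dipalmitate: the oxirane (C5–O, C6–O) is made last, by one O-atom transfer to the β-ring C5=C6 bond of the finished, unprotected C72 diester. This copies the epoxidase step that ends the xanthophyll pathway.
2. Lutein dipalmitate ⇒ lutein + 2 palmitoyl chloride (two ester C–O bonds). The esters also switch off hydroxyl-directed attack on the wrong face and on the ε-ring alkene.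
3. Ring order: the ε- and β-cyclohexene rings are taken from lutein as the plant's lycopene cyclases built them. The oxirane is the only ring closed in the flask and is closed last.
4. Stereocentres: C3, C3′ and C6′ come from lutein and are never touched at carbon. C5 and C6 are set in the last step, with only modest face control (see step 2).

## Route

**Step 1**
Reactants: 1 lutein; 2 palmitoyl chloride (2.6 equiv)
Product: 5 lutein dipalmitate, via lutein 3-monopalmitate 3 (not isolated), via lutein 3′-monopalmitate 4 (not isolated)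
Conditions: pyridine (6 equiv), DMAP (0.1 equiv), CH2Cl2, 0 °C → rt, dark, Ar
Reagents that add atoms: none
Why: Nucleophilic acyl substitution (Einhorn/DMAP acylation via the N-acylpyridinium ion) takes place at oxygen only, so C3, C3′ and C6′ keep their configuration, and the pyridine keeps the medium free of HCl so the acid-labile allylic 3′-carbinol does not ionise.

**Step 2**
Reactants: 5 lutein dipalmitate
Product: 6 lutein 5,6-epoxide dipalmitate (target)
Conditions: DMDO (1.05 equiv, ca. 0.07 M in acetone), CH2Cl2, −20 °C, dark, Ar; then SiO2 (1% Et3N) and crystallisation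
Reagents that add atoms: dimethyldioxirane (DMDO), CC1(C)OO1
Why: Dioxirane epoxidation (concerted electrophilic O-atom transfer, the laboratory counterpart of the enzymatic epoxidation) should pick C5=C6 as the only tetrasubstituted, most electron-rich alkene (the ε-ring alkene is trisubstituted and deactivated by its allylic ester), it delivers O to both carbons from one face so C5 and C6 are set together, and with the non-hydrogen-bonding C3 palmitate the face is chosen only by ring sterics, so the wanted 5R,6S epimer (O anti to the C3 ester) is expected in about 1:1 at best with the 5S,6R epimer, which is removed by chromatography, while the acid-free medium keeps the 5,6-epoxide from rearranging to the 5,8-furanoid.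

## Compound list

1 | (3R,3′R,6′R)-β,ε-carotene-3,3′-diol (all-E lutein) | O[C@H]1CC(C)(C)C(/C=C/C(C)=C/C=C/C(C)=C/C=C/C=C(C)/C=C/C=C(C)/C=C/[C@H]2C(C)=C[C@H](O)CC2(C)C)=C(C)C1 | starting material

2 | palmitoyl chloride (hexadecanoyl chloride) | CCCCCCCCCCCCCCCC(Cl)=O | starting material

3 | lutein 3-monopalmitate, (3R,3′R,6′R)-3′-hydroxy-β,ε-caroten-3-yl hexadecanoate (ester on the β-ring) | CCCCCCCCCCCCCCCC(=O)O[C@H]1CC(C)(C)C(/C=C/C(C)=C/C=C/C(C)=C/C=C/C=C(C)/C=C/C=C(C)/C=C/[C@H]2C(C)=C[C@H](O)CC2(C)C)=C(C)C1 | intermediate

4 | lutein 3′-monopalmitate, (3R,3′R,6′R)-3-hydroxy-β,ε-caroten-3′-yl hexadecanoate (ester on the ε-ring) | O[C@H]1CC(C)(C)C(/C=C/C(C)=C/C=C/C(C)=C/C=C/C=C(C)/C=C/C=C(C)/C=C/[C@H]2C(C)=C[C@H](OC(=O)CCCCCCCCCCCCCCC)CC2(C)C)=C(C)C1 | intermediate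

5 | lutein dipalmitate (helenien), (3R,3′R,6′R)-β,ε-carotene-3,3′-diyl dihexadecanoate | CCCCCCCCCCCCCCCC(=O)O[C@H]1CC(C)(C)C(/C=C/C(C)=C/C=C/C(C)=C/C=C/C=C(C)/C=C/C=C(C)/C=C/[C@H]2C(C)=C[C@H](OC(=O)CCCCCCCCCCCCCCC)CC2(C)C)=C(C)C1 | intermediate

6 | lutein 5,6-epoxide dipalmitate, (3S,5R,6S,3′R,6′R)-5,6-epoxy-5,6-dihydro-β,ε-carotene-3,3′-diyl dihexadecanoate (all-E; oxirane anti to the C3 ester) | CCCCCCCCCCCCCCCC(=O)O[C@H]1CC(C)(C)[C@]2(/C=C/C(C)=C/C=C/C(C)=C/C=C/C=C(C)/C=C/C=C(C)/C=C/[C@H]3C(C)=C[C@H](OC(=O)CCCCCCCCCCCCCCC)CC3(C)C)O[C@]2(C)C1 | target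

## Count and risks

Total step count: 2. Longest linear sequence: 2.

The route has only two steps, so both are ranked; there is no third.

**Most likely to fail: step 2.** Three things can go wrong:
- **Face selectivity.** The pseudo-axial C1 methyl sits on the face anti to the equatorial C3 ester, so the ring itself leans towards the unwanted syn epoxide. Peracids on 3-acyloxy β-end groups give syn-rich mixtures (roughly 1:3 against the target). The dioxirane is chosen because dioxiranes are less sensitive than peracids to an allylic axial methyl in Δ5-steroids, but a ratio better than 1:1 is not expected.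
- **Separation.** The two C72 diester epimers may be hard to separate.
- **Over-oxidation.** Some attack on the chain or ε-ring alkenes is possible.

Fallback, setting out from 1 and returning at 6: lutein 1 is acetylated (Ac2O, pyridine, rt) to lutein diacetate F1. F1 is epoxidised with monoperoxyphthalic acid in Et2O, the classical conditions for this ester class, to lutein 5,6-epoxide diacetate F2, which forms together with its 5S,6R epimer. Methanolysis (cat. K2CO3, MeOH–THF) gives lutein 5,6-epoxide F3. As small polar diols the two 5,6-epimers should separate far more easily than the C72 diesters (CaCO3 or diol-phase chromatography). Pure F3 is then acylated with 2 (pyridine, DMAP, CH2Cl2, 0 °C) to give 6. The approach changes: the oxirane is closed before the palmitates are on, and the stereochemical problem is solved by separating diols instead of C72 diesters.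

**Second: step 1.** The acid chloride could ionise the allylic 3′-carbinol (3′-epimerisation, anhydrolutein) or stall at monoesters 3 and 4.

Fallback, setting out from 1 and returning at 5: lutein 1 is transesterified with vinyl palmitate over immobilised Candida antarctica lipase B (toluene, 45 °C, 4 Å MS). This is a neutral, enzyme-mediated acyl transfer in place of acid-chloride chemistry. It makes no new compound (F0).

## Further compounds

F1 | step 2 | lutein diacetate, (3R,3′R,6′R)-β,ε-carotene-3,3′-diyl diacetate | CC(=O)O[C@H]1CC(C)(C)C(/C=C/C(C)=C/C=C/C(C)=C/C=C/C=C(C)/C=C/C=C(C)/C=C/[C@H]2C(C)=C[C@H](OC(C)=O)CC2(C)C)=C(C)C1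

F2 | step 2 | lutein 5,6-epoxide diacetate, (3S,5R,6S,3′R,6′R)-5,6-epoxy-5,6-dihydro-β,ε-carotene-3,3′-diyl diacetate | CC(=O)O[C@H]1CC(C)(C)[C@]2(/C=C/C(C)=C/C=C/C(C)=C/C=C/C=C(C)/C=C/C=C(C)/C=C/[C@H]3C(C)=C[C@H](OC(C)=O)CC3(C)C)O[C@]2(C)C1

F3 | step 2 | lutein 5,6-epoxide, (3S,5R,6S,3′R,6′R)-5,6-epoxy-5,6-dihydro-β,ε-carotene-3,3′-diol | O[C@H]1CC(C)(C)[C@]2(/C=C/C(C)=C/C=C/C(C)=C/C=C/C=C(C)/C=C/C=C(C)/C=C/[C@H]3C(C)=C[C@H](O)CC3(C)C)O[C@]2(C)C1

F0 | step 1 | none | none
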